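## Retrosynthetic overview

1. Target 13 (meso tetrahydrofuran) ⇐ both benzylic C–O bonds: erythro 8–8′-linked bis(p-quinone methide) 10 + H2O (hydration, then oxa-1,6-addition), the ring closure by which 9,9′-diacyl-7,7′-epoxylignans are thought to arise in plants.
2. 10 is not made by free-radical 8–8′ coupling of (E)-caffeyl acetate, which is threo-selective (3,4-trans series) and diverted to benzodioxanes by the catechol. It is unmasked instead by two-electron oxidative scission of the C7–C7′ bond of cyclobutane 8, a net insertion of a water-derived oxygen into a photodimer.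
3. 8 ⇐ hexaol 7 ⇐ β-truxinate cyclophane 6 ⇐ template-directed [2+2] photodimerisation of two diacetylcaffeoyl units on naphthalene-1,8-diol, which fixes C8/C8′ cis.
4. Ring order: cyclobutane (step 3, sacrificial) → tetrahydrofuran (step 6, the only ring of the target; C2/C5 set under thermodynamic control).

Assumption: the given SMILES is the meso compound (2R,3S,4R,5S; 2,3-trans, 3,4-cis, 4,5-trans; mirror plane through O1), so it is achiral, has no enantiomer, and only relative configuration has to be controlled.

## Route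

Step 1
Reactants: 1 (E)-caffeic acid
Product: 2 (E)-3-(3,4-diacetoxyphenyl)acrylic acid
Conditions: Ac2O (3 equiv), pyridine, 0 °C → rt; then H2O, 1 M HCl
Reagents that add atoms: acetic anhydride, CC(=O)OC(C)=O
Why: Pyridine-mediated O-acetylation (nucleophilic acyl substitution) masks both phenols for the acid-chloride chemistry, any mixed anhydride at CO2H is hydrolysed on aqueous work-up, and no stereocentre is involved.

Step 2
Reactants: 2 (E)-3-(3,4-diacetoxyphenyl)acrylic acid (2.2 equiv); 3 naphthalene-1,8-diol (1 equiv)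
Product: 5 naphthalene-1,8-diyl bis[(E)-3-(3,4-diacetoxyphenyl)acrylate], via 3,4-diacetoxycinnamoyl chloride 4 (not isolated)
Conditions: (COCl)2, cat. DMF, CH2Cl2, 0 °C → rt, evaporate; then 3, pyridine, CH2Cl2, 0 °C → rt
Reagents that add atoms: oxalyl chloride, O=C(Cl)C(=O)Cl (supplies only the Cl of 4, which is lost again; no reagent atom remains in 5)
Why: Vilsmeier-type acid chloride formation followed by Schotten–Baumann-type O-acylation of both peri-hydroxyls; aryl acetates and the E-alkene are inert to these conditions.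

Step 3
Reactants: 5 naphthalene-1,8-diyl bis[(E)-3-(3,4-diacetoxyphenyl)acrylate]
Product: 6 naphthalene-1,8-diyl (1R,2S,3R,4S)-3,4-bis(3,4-diacetoxyphenyl)cyclobutane-1,2-dicarboxylate (cyclic diester; meso β-truxinate)
Conditions: hν (365 nm LED), crystalline powder/thin film, rt, N2
Reagents that add atoms: none
Why: Template-directed intramolecular [2+2] photocycloaddition, in which the peri-diester holds the two E-cinnamoyl C=C bonds parallel, head-to-head and within the Schmidt distance, so suprafacial addition gives only the syn head-to-head cyclobutane; this sets the two carboxyl-bearing carbons (future C3/C4) cis (meso) and each aryl trans to its neighbouring carboxyl, a relationship that threo-selective radical coupling of (E)-monolignols does not give.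

Step 4
Reactants: 6 naphthalene-1,8-diyl (1R,2S,3R,4S)-3,4-bis(3,4-diacetoxyphenyl)cyclobutane-1,2-dicarboxylate
Product: 7 [(1R,2S,3R,4S)-3,4-bis(3,4-dihydroxyphenyl)cyclobutane-1,2-diyl]dimethanol (meso)
Conditions: LiAlH4 (6 equiv), THF, 0 °C → rt; 1 M HCl work-up under Ar
Reagents that add atoms: none
Why: LiAlH4 ester reduction cleaves both naphthyl esters to CH2OH (releasing template 3 for re-use) and strips the four aryl acetates in the same operation, and the aldehyde stage is reduced faster than it can enolise at 0 °C, so the cis relationship of the CH2OH-bearing carbons is kept.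

Step 5
Reactants: 7 [(1R,2S,3R,4S)-3,4-bis(3,4-dihydroxyphenyl)cyclobutane-1,2-diyl]dimethanol
Product: 8 [(1R,2S,3R,4S)-3,4-bis(3,4-dihydroxyphenyl)cyclobutane-1,2-diyl]bis(methylene) diacetate (meso)
Conditions: Novozym 435 (immobilised CAL-B), vinyl acetate (10 equiv), THF, 40 °C
Reagents that add atoms: vinyl acetate, CC(=O)OC=C
Why: Lipase-catalysed irreversible transesterification is chemoselective for primary aliphatic OH over phenolic OH (as in hydroxytyrosol → hydroxytyrosyl acetate), and the acetates are installed now so that, as with γ-acylated monolignols in nature, the 9-oxygens cannot intercept the quinone methides of step 6; no stereocentre is touched.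

Step 6
Reactants: 8 [(1R,2S,3R,4S)-3,4-bis(3,4-dihydroxyphenyl)cyclobutane-1,2-diyl]bis(methylene) diacetate
Product: 13 meso-[(2R,3S,4R,5S)-2,5-bis(3,4-dihydroxyphenyl)oxolane-3,4-diyl]bis(methylene) diacetate (target), via mono-o-quinone 9 (not isolated), via meso-bis(quinone methide) 10 (not isolated), via hydroxy quinone methide 11 (not isolated), via cis-epimer 12 (not isolated)
Conditions: Ag2O (1.05 equiv), acetone–H2O 4:1 (3 mM), 0 °C → rt, dark, Ar; filter (Celite); then TsOH·H2O (10 mol %), 35 °C
Reagents that add atoms: water, O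
Why: Proposed new method: two-electron oxidation of one catechol gives o-quinone 9, a strained vinylogous donor–acceptor cyclobutane (4-hydroxyaryl donor on C7′, quinone acceptor on C7) whose doubly benzylic C7–C7′ bond breaks (Grob-type retro-vinylogous-Michael heterolysis, or β-scission at the semiquinone stage, driven by about 26 kcal/mol of ring strain) to the meso bis(p-quinone methide) 10, i.e. the intermediate of monolignol-acetate 8–8′ coupling but with the erythro C8/C8′ configuration inherited unchanged from 8; 10 adds water at one methide carbon (1,6-addition) to give 11, whose benzylic OH closes the ring by 5-exo oxa-1,6-addition to the second quinone methide; C2 and C5 are set under thermodynamic control (each aryl trans to its neighbouring CH2OAc) because the p-hydroxybenzyl ether reopens to 11 under the acidic finish, so the kinetic cis-epimer 12 drains into 13; the closest known reaction types are the o-quinone → p-quinone methide isomerisation of 4-alkylcatechol quinones, ring-opening of p-hydroxyaryl donor–acceptor cyclopropanes/cyclobutanes to p-quinone methides, electron-transfer C–C scission of 1,2-diarylcyclobutanes, and water trapping of β–β bis(quinone methides) from γ-acylated monolignols to tetrahydrofurans.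

## Compound list

1 | (E)-caffeic acid | O=C(O)/C=C/c1ccc(O)c(O)c1 | starting material
2 | (E)-3-(3,4-diacetoxyphenyl)acrylic acid | CC(=O)Oc1ccc(/C=C/C(=O)O)cc1OC(C)=O | intermediate
3 | naphthalene-1,8-diol (template, recovered in step 4) | Oc1cccc2cccc(O)c12 | starting material
4 | (E)-3-(3,4-diacetoxyphenyl)acryloyl chloride | CC(=O)Oc1ccc(/C=C/C(=O)Cl)cc1OC(C)=O | intermediate (not isolated)
5 | naphthalene-1,8-diyl bis[(E)-3-(3,4-diacetoxyphenyl)acrylate] | CC(=O)Oc1ccc(/C=C/C(=O)Oc2cccc3cccc(OC(=O)/C=C/c4ccc(OC(C)=O)c(OC(C)=O)c4)c23)cc1OC(C)=O | intermediate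
6 | naphthalene-1,8-diyl (1R,2S,3R,4S)-3,4-bis(3,4-diacetoxyphenyl)cyclobutane-1,2-dicarboxylate (meso; aryls cis, carboxyls cis, aryl/carboxyl trans) | O=C1Oc2cccc3cccc(OC(=O)[C@@H]4[C@@H](c5ccc(OC(C)=O)c(OC(C)=O)c5)[C@@H](c5ccc(OC(C)=O)c(OC(C)=O)c5)[C@@H]41)c23 | intermediate
7 | [(1R,2S,3R,4S)-3,4-bis(3,4-dihydroxyphenyl)cyclobutane-1,2-diyl]dimethanol (meso) | OC[C@@H]1[C@@H](c2ccc(O)c(O)c2)[C@@H](c2ccc(O)c(O)c2)[C@@H]1CO | intermediate
8 | [(1R,2S,3R,4S)-3,4-bis(3,4-dihydroxyphenyl)cyclobutane-1,2-diyl]bis(methylene) diacetate (meso) | CC(=O)OC[C@@H]1[C@@H](c2ccc(O)c(O)c2)[C@@H](c2ccc(O)c(O)c2)[C@@H]1COC(C)=O | intermediate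
9 | mono-o-quinone of 8 (racemic, either ring oxidised; one enantiomer drawn) | CC(=O)OC[C@@H]1[C@@H](C2=CC(=O)C(=O)C=C2)[C@@H](c2ccc(O)c(O)c2)[C@@H]1COC(C)=O | intermediate (not isolated)
10 | meso-(2R,3S)-2,3-bis[(3-hydroxy-4-oxocyclohexa-2,5-dien-1-ylidene)methyl]butane-1,4-diyl diacetate | CC(=O)OC[C@@H](C=C1C=CC(=O)C(O)=C1)[C@H](COC(C)=O)C=C1C=CC(=O)C(O)=C1 | intermediate (not isolated)
11 | water adduct of 10: benzylic alcohol on one arm, quinone methide on the other (racemic; both carbinol epimers, carbinol centre left undefined) | CC(=O)OC[C@@H](C=C1C=CC(=O)C(O)=C1)[C@H](COC(C)=O)C(O)c1ccc(O)c(O)c1 | intermediate (not isolated)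
12 | rac-[(2R,3S,4R,5R)-2,5-bis(3,4-dihydroxyphenyl)oxolane-3,4-diyl]bis(methylene) diacetate (2,3-trans, 3,4-cis, 4,5-cis; one enantiomer drawn) | CC(=O)OC[C@@H]1[C@H](COC(C)=O)[C@H](c2ccc(O)c(O)c2)O[C@H]1c1ccc(O)c(O)c1 | intermediate (not isolated)
13 | meso-[(2R,3S,4R,5S)-2,5-bis(3,4-dihydroxyphenyl)oxolane-3,4-diyl]bis(methylene) diacetate (2,3-trans, 3,4-cis, 4,5-trans) | CC(=O)OC[C@@H]1[C@H](COC(C)=O)[C@@H](c2ccc(O)c(O)c2)O[C@H]1c1ccc(O)c(O)c1 | target

## Step count and risks

Total step count: 6. Longest linear sequence: 6 (1 → 2 → 5 → 6 → 7 → 8 → 13; template 3 enters in step 2).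

**Step 6 (highest risk).** The o-quinone 9 may fail to fragment and instead couple with the neighbouring cis-aryl ring, the catechols of the product may be over-oxidised, or the acidic finish may drift to an aryltetralin by Friedel–Crafts closure. The fallback sets out from 8 and returns at 13. It replaces phenol oxidation by radical-cation chemistry on a protected substrate and brings the oxygen in from O2. Silylation of 8 (TBSCl, imidazole, DMF) gives the tetrakis(tert-butyldimethylsilyl) ether F1. Electron-transfer photo-oxygenation (9,10-dicyanoanthracene cat., O2, hν > 400 nm, MeCN) cleaves the same C7–C7′ bond in the arene radical cation and traps the 1,4-radical cation as the cis-4,5-bis(acetoxymethyl)-3,6-diaryl-1,2-dioxane F2. Zn/AcOH reduces the peroxide to the erythro 1,4-diaryl-butane-1,4-diol F3. Et3N·3HF followed by cat. TsOH removes the silyl groups and closes the ring by p-quinone-methide cyclodehydration under thermodynamic control to 13.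

**Step 4.** The aluminium-bound polyphenol may be hard to free cleanly, or hydride reduction of the strained cis-diester may be incomplete or epimerising. The fallback sets out from 6 and returns at 7. Saponification (KOH, degassed aq. MeOH–THF, then HCl) releases the template and the acetates to give 3,3′,4,4′-tetrahydroxy-β-truxinic acid F4, and borane (BH3·THF, 0 °C → rt, MeOH/HCl work-up) reduces the diacid to 7 without an aluminium hydride.

**Step 5.** The lipase may acetylate the hindered second CH2OH slowly or not at all. The fallback sets out from 7 and returns at 8. Exhaustive acetylation (Ac2O, pyridine, cat. DMAP) gives the cyclobutane hexaacetate F5, and chemoselective methanolysis of the four aryl acetates (NH4OAc, MeOH–H2O, rt, Ar) leaves the two primary acetates and gives 8.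

## Further compounds

F1 | step 6 | [(1R,2S,3R,4S)-3,4-bis[3,4-bis(tert-butyldimethylsilyloxy)phenyl]cyclobutane-1,2-diyl]bis(methylene) diacetate | CC(=O)OC[C@@H]1[C@@H](c2ccc(O[Si](C)(C)C(C)(C)C)c(O[Si](C)(C)C(C)(C)C)c2)[C@@H](c2ccc(O[Si](C)(C)C(C)(C)C)c(O[Si](C)(C)C(C)(C)C)c2)[C@@H]1COC(C)=O
F2 | step 6 | cis-4,5-bis(acetoxymethyl)-3,6-bis[3,4-bis(tert-butyldimethylsilyloxy)phenyl]-1,2-dioxane (C3/C6 epimer mixture) | CC(=O)OC[C@@H]1[C@H](COC(C)=O)C(c2ccc(O[Si](C)(C)C(C)(C)C)c(O[Si](C)(C)C(C)(C)C)c2)OOC1c1ccc(O[Si](C)(C)C(C)(C)C)c(O[Si](C)(C)C(C)(C)C)c1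
F3 | step 6 | meso-(2R,3S)-2,3-bis{[3,4-bis(tert-butyldimethylsilyloxy)phenyl](hydroxy)methyl}butane-1,4-diyl diacetate (carbinol epimer mixture) | CC(=O)OC[C@@H](C(O)c1ccc(O[Si](C)(C)C(C)(C)C)c(O[Si](C)(C)C(C)(C)C)c1)[C@H](COC(C)=O)C(O)c1ccc(O[Si](C)(C)C(C)(C)C)c(O[Si](C)(C)C(C)(C)C)c1
F4 | step 4 | (1R,2S,3R,4S)-3,4-bis(3,4-dihydroxyphenyl)cyclobutane-1,2-dicarboxylic acid (meso) | O=C(O)[C@@H]1[C@@H](c2ccc(O)c(O)c2)[C@@H](c2ccc(O)c(O)c2)[C@@H]1C(=O)O
F5 | step 5 | [(1R,2S,3R,4S)-3,4-bis(3,4-diacetoxyphenyl)cyclobutane-1,2-diyl]bis(methylene) diacetate (meso) | CC(=O)OC[C@@H]1[C@@H](c2ccc(OC(C)=O)c(OC(C)=O)c2)[C@@H](c2ccc(OC(C)=O)c(OC(C)=O)c2)[C@@H]1COC(C)=O
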